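## Analysis of the target

The target consists of two naphthalene-derived halves joined by one C(sp3)–C(sp2) bond. One half is a 5-methoxy-1-tetralol (aromatic ring A fused to the saturated ring B); its C4 is bonded to C2' of an 8-methoxy-1-naphthol (rings C and D). There are two stereocentres, the carbinol carbon C1 (S) and the doubly benzylic methine C4 (R). Read from the SMILES, the hydroxyl and the naphthyl group lie on opposite faces of ring B, so the relationship is 1,4-trans. The two centres are separated by the C2–C3 ethylene unit, so neither can easily direct the other in a simple tetralin, and C4 is crowded by the peri methoxy group on C5 and the ortho hydroxyl of the naphthol. Sensitive points are the secondary benzylic alcohol (ionisation, elimination towards a naphthalene, hydrogenolysis), the electron-rich free naphthol (oxidation, ortho-quinone methide formation through C4) and the aryl methyl ethers, which exclude harsh Lewis acids. The difficulty is to forge the hindered C4–aryl connection, to control a remote trans relationship and to reach one enantiomer. The strategy rests on one feature: the C1 oxygen and the C4 substituent sit on the two benzylic positions of ring A (on C8a and on C4a, the latter next to the methoxy carbon C5). This is the bridgehead pattern of a 1,4-epoxy-1,4-dihydronaphthalene, in which one oxygen atom spans C1 and C4.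

## Retrosynthetic reasoning

Tetralin numbering of the target is used throughout the discussion (C1 carbinol, C4 aryl-bearing carbon, C4a and C8a ring fusion, C5 methoxy carbon; primed numbers for the naphthol).

**13 back to 12.** The last bond cut is the O–CH2Ph bond of benzyl ether 12. The naphthol oxygen must be masked all the way, because a free ortho hydroxyl would turn any C4 cation into an ortho-quinone methide and would interfere with alkylation and coupling steps. A benzyl ether tolerates base, fluoride, hydride and palladium coupling, and it leaves by neutral hydrogenolysis, which the benzylic alcohol should survive.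

**12 back to 11.** No skeletal bond is cut between 12 and the racemic trans alcohol 11; the two differ only in enantiomeric purity. The C1 hydroxyl is the only handle an enzyme can use, and it first appears in 11, so the resolution is placed there. The forward step has to acylate one enantiomer and leave the (1S,4R) alcohol.

**11 back to 10.** The C4–H bond is exchanged for a C4–O bond to the C1 oxygen, which gives bridged ether 10. This is done because a 1,4-trans relationship is hard to set across an open ring B. In 10 the oxygen is necessarily bonded to C1 and C4 on the same face. Replacing the C4–O bond by C4–H on that same face therefore puts the aryl group trans to the C1 oxygen. The forward reaction must break only the tertiary, doubly benzylic C4–O bond and deliver hydrogen with retention.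

**10 back to 9.** The C2–C3 single bond is taken back to the double bond of 9. Nothing is built here, but the alkene reveals the diene origin of C1–C4. The forward step is a reduction of a strained alkene that must not touch the benzyl ether or the benzylic C–O bonds.

**9 back to 6 and 8.** The two bonds from ring A to the bridgeheads, C4–C4a and C8a–C1, are cut together in a retro-[4+2]. This gives furan 6, which carries C1–C4, the oxygen and the naphthyl group, and 3-methoxybenzyne 8, released from silyl triflate 7. The cut is made here because both bonds end on adjacent ring-A carbons, which is the signature of an aryne. It also forms the hindered C4–C4a bond in a strain-driven step, and ring A arrives with its methoxy group from a purchased reagent. The forward step has to place the aryl-bearing furan carbon next to the methoxy carbon.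

**6 back to 4 and 5.** The aryl–furan bond between C2' and the furan α-carbon is cut to bromide 4 and boronic acid 5. A palladium cross-coupling is the most dependable way to make a biaryl-type bond at an ortho-substituted position, and it keeps the precursor synthesis short.

**4 back to 1.** Bromide 4 is traced through bromonaphthol 3 and monoether 2 to diol 1 by cutting, in turn, the O–benzyl bond, the C2'–Br bond and one O–methyl bond. The order matters: bromination needs the free hydroxyl to direct it to the ortho carbon, and monomethylation relies on the peri hydrogen bond to differentiate the two hydroxyls.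

## Alternatives that were turned down

**Alternative 1: toluate-anion annulation that builds the naphthol ring last.**
- Disconnection: ring C is cut at C4'–C3' and C2'–C1'.
- Forward key step: the benzylic anion of ethyl 2-methoxy-6-methylbenzoate A1 adds to the vinyl sulfoxide A2, a trans-1,4-disubstituted tetralin. The α-sulfinyl carbanion closes on the ester, and loss of the sulfenic acid aromatises the ring to the C1 silyl ether A3.
- For it: the naphthol substitution is unambiguous and needs no protecting group. The tetralin stereocentres can be made enantioenriched beforehand, so no resolution is needed. On absolute stereocontrol it is stronger than the chosen route.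
- Against it: A2 already contains ring B, the crowded C4 next to the peri methoxy group and the 1,4-trans pair. The real problem of the target is only moved into a precursor that needs a long synthesis. The acceptor is an α-branched vinyl sulfoxide with a bulky secondary substituent, so conjugate addition must compete with self-condensation of the toluate. C4–H in A2 is benzylic and allylic, so the strong base may epimerise it or move the double bond.
- Comparison: the chosen route makes ring B, both ring-A bonds and the 1,4 relationship in one step from two simple aromatic fragments. In exchange it gives up enantiocontrol and loses half the material at the resolution.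

**Alternative 2: photoenol Diels–Alder across C1 and C4.**
- Disconnection: ring B is cut at C1–C2 and C3–C4.
- Forward key step: irradiation of aldehyde A4 gives a hydroxy-ortho-quinodimethane, which is trapped by the appropriate enantiomer of the chiral acrylimide A5 to give the all-cis adduct A6.
- For it: ring B, two C–C bonds and three stereocentres arise in one operation. Absolute configuration would come from the auxiliary, and the arene pattern is fixed beforehand, so there is no regiochemical question on ring A. On both points it is stronger than the chosen route.
- Against it: A6 carries a carboxyl carbon on C2 that the target lacks, so auxiliary cleavage and a decarboxylation are needed. Its C1 hydroxyl is cis to the C4 aryl group, so C1 must also be inverted. That is four or more corrective steps after the key step. The diene terminus that becomes C4 bears the bulky naphthyl group next to a methoxy group, and facial control by an oxazolidinone without a chelating Lewis acid is doubtful for a short-lived photoenol.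
- Comparison: the chosen route brings no extra carbon, and the oxygen bridge gives the trans relationship directly.

**Alternative 3: rhodium-catalysed [2+2+2] that builds rings A and B together.**
- Disconnection: ring A is cut at C4a–C8a, C5–C6 and C7–C8.
- Forward key step: the siloxy-diyne A7 and acetylene A8 are cyclotrimerised by a cationic rhodium bisphosphine catalyst to the bis-silyl ether A9.
- For it: the benzene ring is assembled with a fully defined substitution pattern, which is stronger than an aryne on regiochemistry. Both stereocentres are set beforehand and are not touched.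
- Against it: A7 is an acyclic diyne with two remote stereocentres, each needing its own asymmetric step. It also has a hydrolytically fragile siloxyalkyne and the crowded propargylic C4. Gaseous A8 must outcompete self-trimerisation of the diyne. A9 has a silyl ether where the target has a methyl ether, so desilylation, methylation and two further deprotections follow. It would be the longest route.
- Comparison: the chosen route starts from purchased aromatic rings and spends its steps on the one bond construction that matters.

Key step: step 5

## Route

Remark: 9, 10 and 11 are racemic; they are marked rac and written with the SMILES of the enantiomer that leads to the target. Systematic names of the bridged compounds number the aryl-bearing bridgehead as position 1, which is C4 of the target.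

Step 1
Reactants: 1 naphthalene-1,8-diol
Product: 2 8-methoxynaphthalen-1-ol
Conditions: MeI (1.05 equiv), K2CO3, degassed acetone, rt → 40 °C, argon
Reagents that add atoms: iodomethane, CI
Why: Williamson ether synthesis on the mono-phenoxide; the first deprotonation of the peri-diol is favoured by the intramolecular hydrogen bond, and in the monoether the remaining hydroxyl is locked in an O–H···OMe hydrogen bond and is much less acidic, so one equivalent of MeI should stop at 2.

Step 2
Reactants: 2 8-methoxynaphthalen-1-ol
Product: 3 2-bromo-8-methoxynaphthalen-1-ol
Conditions: NBS (1.0 equiv), i-Pr2NH (10 mol %), CH2Cl2, 0 °C → rt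
Reagents that add atoms: N-bromosuccinimide, O=C1CCC(=O)N1Br
Why: Amine-mediated ortho-bromination of a phenol (electrophilic aromatic substitution): the amine forms an N-bromoamine that is hydrogen-bonded to the naphthol and hands bromine to the adjacent carbon C2 instead of the para carbon C4; one equivalent at low temperature limits dibromination.

Step 3
Reactants: 3 2-bromo-8-methoxynaphthalen-1-ol
Product: 4 1-(benzyloxy)-2-bromo-8-methoxynaphthalene
Conditions: BnBr, K2CO3, DMF, 60 °C
Reagents that add atoms: benzyl bromide, BrCc1ccccc1
Why: Williamson ether synthesis; the phenoxide is flanked by bromine and the peri methoxy group, hence the polar solvent and gentle heating, and the benzyl ether should tolerate the base, fluoride, diimide and hydride of the later steps.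

Step 4
Reactants: 4 1-(benzyloxy)-2-bromo-8-methoxynaphthalene; 5 furan-2-ylboronic acid
Product: 6 2-[1-(benzyloxy)-8-methoxynaphthalen-2-yl]furan
Conditions: 5 (1.8 equiv), Pd(PPh3)4 (5 mol %), aq. Na2CO3, DME, 80 °C
Reagents that add atoms: none
Why: Suzuki–Miyaura cross-coupling: oxidative addition of zerovalent palladium into the C–Br bond, transfer of the furyl group from boron and reductive elimination give the aryl–furan bond; the boronic acid is used in excess because 2-heteroarylboronic acids protodeboronate in aqueous base.

Step 5
Reactants: 6 2-[1-(benzyloxy)-8-methoxynaphthalen-2-yl]furan; 7 3-methoxy-2-(trimethylsilyl)phenyl trifluoromethanesulfonate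
Product: 9 rac-(1S,4S)-1-[1-(benzyloxy)-8-methoxynaphthalen-2-yl]-8-methoxy-1,4-dihydro-1,4-epoxynaphthalene, via 3-methoxybenzyne 8 (not isolated)
Conditions: 7 (1.5 equiv), CsF (3 equiv), MeCN, rt; chromatography on base-washed silica
Reagents that add atoms: none
Why: Fluoride attacks silicon of 7 and the aryl anion expels the ortho triflate, so 3-methoxybenzyne 8 is released slowly at room temperature and is trapped by the furan ring of 6 in a concerted but asynchronous Diels–Alder reaction; the closest known reaction type is the aryne–furan [4+2] cycloaddition that gives 1,4-dihydro-1,4-epoxynaphthalenes. Ring B closes by this [4+2] cycloaddition, the bonds C4–C4a and C8a–C1 forming on one face of the furan, whose oxygen becomes the one-atom bridge of an oxabicyclo[2.2.1]heptadiene. Both new stereocentres, C1 and C4, are bridgeheads: their relative configuration is dictated by the bicyclic geometry, so no diastereomer can form, and as no chiral element is present 9 is racemic. The step needs regioselectivity: the inductively withdrawing methoxy group makes the aryne carbon meta to it the electrophilic one, the unsubstituted α-carbon of the 2-arylfuran is its most nucleophilic position, and pairing these two in the leading bond (C8a–C1) leaves the aryl-bearing carbon to bond to the aryne carbon next to the methoxy group (C4–C4a). This polar preference has to outweigh the repulsion between the methoxy group and the bridgehead aryl group, which is why the small methyl ether is kept on the aryne. Chemoselectivity should follow from the furan being by far the most reactive diene in 6; the naphthalene and benzyl rings are not expected to compete.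

Step 6
Reactants: 9 rac-(1S,4S)-1-[1-(benzyloxy)-8-methoxynaphthalen-2-yl]-8-methoxy-1,4-dihydro-1,4-epoxynaphthalene
Product: 10 rac-(1S,4S)-1-[1-(benzyloxy)-8-methoxynaphthalen-2-yl]-8-methoxy-1,2,3,4-tetrahydro-1,4-epoxynaphthalene
Conditions: 2-nitrobenzenesulfonohydrazide (3 equiv), Et3N, CH2Cl2, rt
Reagents that add atoms: none
Why: Diimide reduction (concerted syn transfer of two hydrogens from HN=NH generated in the flask) is fast on the strained, norbornene-like C2=C3 bond and cannot hydrogenolyse the benzyl ether or the benzylic C–O bonds of the bridge, which a palladium-catalysed hydrogenation might; the mildly basic conditions also avoid acid-induced isomerisation of 9 to a naphthol, and no stereocentre is formed or touched.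

Step 7
Reactants: 10 rac-(1S,4S)-1-[1-(benzyloxy)-8-methoxynaphthalen-2-yl]-8-methoxy-1,2,3,4-tetrahydro-1,4-epoxynaphthalene
Product: 11 rac-(1S,4R)-4-[1-(benzyloxy)-8-methoxynaphthalen-2-yl]-5-methoxy-1,2,3,4-tetrahydronaphthalen-1-ol
Conditions: i-Bu2AlH (DIBAL-H, 4 equiv), CH2Cl2, −40 °C → rt; aq. potassium sodium tartrate
Reagents that add atoms: none
Why: Reductive cleavage of a benzylic ether C–O bond by a Lewis acidic aluminium hydride: i-Bu2AlH binds the bridging oxygen, the tertiary, doubly benzylic C4–O bond (assisted by the ortho alkoxy groups of both aryl rings and by release of bicyclic strain) ionises while the secondary C1–O bond stays intact, and the hydride of the resulting C1 alkoxyaluminate, held on the face the oxygen has just left, is transferred to C4. C4 is thus set with retention (hydrogen takes the place of oxygen), which puts the aryl group trans to the C1 hydroxyl; the same syn delivery underlies retentive acetal openings with this reagent.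

Step 8
Reactants: 11 rac-(1S,4R)-4-[1-(benzyloxy)-8-methoxynaphthalen-2-yl]-5-methoxy-1,2,3,4-tetrahydronaphthalen-1-ol
Product: 12 (1S,4R)-4-[1-(benzyloxy)-8-methoxynaphthalen-2-yl]-5-methoxy-1,2,3,4-tetrahydronaphthalen-1-ol (recovered unreacted alcohol)
Conditions: immobilised Candida antarctica lipase B, vinyl acetate (3 equiv), t-BuOMe, 35 °C, run to just past half conversion; chromatography
Reagents that add atoms: none
Why: Lipase-catalysed kinetic resolution by enantioselective transesterification: the empirical size rule for lipase acylation of secondary alcohols, which holds for 1-tetralols, predicts that the enantiomer with R configuration at C1 (aryl side large, CH2 side medium) is acylated, so the (1S,4R) alcohol should remain and is separated from the (1R,4S) acetate; no stereocentre is formed, the enantiomers are only sorted, and at most half of 11 can be recovered.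

Step 9
Reactants: 12 (1S,4R)-4-[1-(benzyloxy)-8-methoxynaphthalen-2-yl]-5-methoxy-1,2,3,4-tetrahydronaphthalen-1-ol
Product: 13 (1S,4R)-4-(1-hydroxy-8-methoxynaphthalen-2-yl)-5-methoxy-1,2,3,4-tetrahydronaphthalen-1-ol
Conditions: H2 (1 atm), 10 % Pd/C, EtOAc, rt, stopped at full conversion
Reagents that add atoms: none
Why: Hydrogenolysis of an aryl benzyl ether over palladium on carbon; in neutral ethyl acetate the O–CH2Ph bond should cleave much faster than the secondary benzylic C1–OH bond, and neither stereocentre is affected.

## Compound list

1 | naphthalene-1,8-diol | Oc1cccc2cccc(O)c12 | starting material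
2 | 8-methoxynaphthalen-1-ol | COc1cccc2cccc(O)c12 | intermediate
3 | 2-bromo-8-methoxynaphthalen-1-ol | COc1cccc2ccc(Br)c(O)c12 | intermediate
4 | 1-(benzyloxy)-2-bromo-8-methoxynaphthalene | COc1cccc2ccc(Br)c(OCc3ccccc3)c12 | intermediate
5 | furan-2-ylboronic acid | OB(O)c1ccco1 | starting material
6 | 2-[1-(benzyloxy)-8-methoxynaphthalen-2-yl]furan | COc1cccc2ccc(-c3ccco3)c(OCc3ccccc3)c12 | intermediate
7 | 3-methoxy-2-(trimethylsilyl)phenyl trifluoromethanesulfonate | COc1cccc(OS(=O)(=O)C(F)(F)F)c1[Si](C)(C)C | starting material
8 | 3-methoxybenzyne (1-methoxy-2,3-didehydrobenzene) | COC1=CC=CC#C1 | intermediate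
9 | rac-(1S,4S)-1-[1-(benzyloxy)-8-methoxynaphthalen-2-yl]-8-methoxy-1,4-dihydro-1,4-epoxynaphthalene | COc1cccc2c1[C@@]1(c3ccc4cccc(OC)c4c3OCc3ccccc3)C=C[C@@H]2O1 | intermediate
10 | rac-(1S,4S)-1-[1-(benzyloxy)-8-methoxynaphthalen-2-yl]-8-methoxy-1,2,3,4-tetrahydro-1,4-epoxynaphthalene | COc1cccc2c1[C@@]1(c3ccc4cccc(OC)c4c3OCc3ccccc3)CC[C@@H]2O1 | intermediate
11 | rac-(1S,4R)-4-[1-(benzyloxy)-8-methoxynaphthalen-2-yl]-5-methoxy-1,2,3,4-tetrahydronaphthalen-1-ol (trans) | COc1cccc2c1[C@@H](c1ccc3cccc(OC)c3c1OCc1ccccc1)CC[C@@H]2O | intermediate
12 | (1S,4R)-4-[1-(benzyloxy)-8-methoxynaphthalen-2-yl]-5-methoxy-1,2,3,4-tetrahydronaphthalen-1-ol | COc1cccc2c1[C@@H](c1ccc3cccc(OC)c3c1OCc1ccccc1)CC[C@@H]2O | intermediate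
13 | (1S,4R)-4-(1-hydroxy-8-methoxynaphthalen-2-yl)-5-methoxy-1,2,3,4-tetrahydronaphthalen-1-ol | COc1cccc2c1[C@@H](c1ccc3cccc(OC)c3c1O)CC[C@@H]2O | target

## Step count and least certain steps

Total: 9 steps. Longest linear sequence: 9 steps, from 1 to 13; 5 and 7 are purchased and enter at steps 4 and 5.

**Step 5 (key step).** The most likely failure is reversed or poor regiochemistry. Steric repulsion between the methoxy group and the bulky ortho-benzyloxynaphthyl group may override the polar bias, so that the aryl bridgehead ends up remote from the methoxy carbon. A second risk is slow trapping at the hindered furan terminus, which lets the aryne be consumed in side reactions.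

Fallback, from bromide 4, returning at 10: the C4–aryl bond is made by carbonyl addition, which removes the regiochemical question.
- Purchased 5-methoxy-3,4-dihydronaphthalen-1(2H)-one F1 is reduced with NaBH4 to 5-methoxy-1,2,3,4-tetrahydronaphthalen-1-ol F2.
- F2 is silylated (TBSCl, imidazole) to the silyl ether F3.
- F3 is oxidised with DDQ in wet dioxane at the benzylic methylene attached to the ring carbon ortho to the methoxy group. This gives 4-[(tert-butyldimethylsilyl)oxy]-8-methoxy-3,4-dihydronaphthalen-1(2H)-one F4.
- Bromine–lithium exchange on 4 (n-BuLi, THF, −78 °C) and transmetalation with CeCl3 give an arylcerium reagent. It adds to F4 to give the tertiary alcohol F5 as a mixture of diastereomers.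
- Bu4NF removes the silyl group to give the diol F6.
- Pyridinium p-toluenesulfonate in CH2Cl2 ionises the tertiary, doubly benzylic carbinol. The remote secondary hydroxyl captures the cation on its own face and closes the oxygen bridge, so both diastereomers should converge on 10.

**Step 7.** Facial control may be lost if the well-stabilised C4 cation lives long enough to be reduced from the other face. This could happen by external hydride or by a 1,5-hydride shift from the O–CH2 group of the benzyl ether. Elimination to the C3–C4 alkene and aluminium-promoted loss of the benzyl group are further possibilities.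

Fallback, from 10, returning at 12: C1 is set by reagent control instead of by the bridge.
- Ionic hydrogenation of 10 (Et3SiH, BF3·OEt2, CH2Cl2, −78 °C, aqueous work-up) needs no facial control. It should give 11 together with the cis alcohol F7.
- The mixture is oxidised with Dess–Martin periodinane to the racemic ketone F8.
- CBS reduction with (R)-2-methyl-CBS-oxazaborolidine and BH3·SMe2 should make C1 S in both enantiomers of F8. The trans product is 12. The cis diastereomer (1S,4S) F9 is removed by chromatography.
- Step 8 is then not needed.

**Step 8.** The acylation may be slow or poorly enantioselective, because the large 4-aryl group has to fit into the enzyme pocket.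

Fallback, from 11, returning at 12: classical resolution through diastereomers.
- Racemic 11 is esterified with (S)-methoxy(phenyl)acetic acid (DCC, DMAP). This gives the (1S,4R) ester F10 and the (1R,4S) ester F11.
- The two are separated by chromatography or crystallisation.
- F10 is saponified (LiOH, THF–water) to 12.

**Step 2.** Bromination may go para to the hydroxyl (C4) or onto the methoxy-bearing ring, or twice. The hydroxyl is tied up in the hydrogen bond to the peri methoxy group and may pair poorly with the amine.

Fallback, from 2, returning at 3: directed ortho-metalation.
- 2 is converted with MOMCl and i-Pr2NEt into 1-methoxy-8-(methoxymethoxy)naphthalene F12.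
- The acetal group directs lithiation (n-BuLi, TMEDA, THF, 0 °C) to the adjacent carbon. Quenching with 1,2-dibromotetrachloroethane gives 2-bromo-8-methoxy-1-(methoxymethoxy)naphthalene F13.
- HCl in methanol removes the acetal to give 3.

## Further compounds

F1 | step 5 | 5-methoxy-3,4-dihydronaphthalen-1(2H)-one | COc1cccc2c1CCCC2=O
F2 | step 5 | rac-5-methoxy-1,2,3,4-tetrahydronaphthalen-1-ol | COc1cccc2c1CCCC2O
F3 | step 5 | rac-tert-butyl[(5-methoxy-1,2,3,4-tetrahydronaphthalen-1-yl)oxy]dimethylsilane | COc1cccc2c1CCCC2O[Si](C)(C)C(C)(C)C
F4 | step 5 | rac-4-[(tert-butyldimethylsilyl)oxy]-8-methoxy-3,4-dihydronaphthalen-1(2H)-one | COc1cccc2c1C(=O)CCC2O[Si](C)(C)C(C)(C)C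
F5 | step 5 | 1-[1-(benzyloxy)-8-methoxynaphthalen-2-yl]-4-[(tert-butyldimethylsilyl)oxy]-8-methoxy-1,2,3,4-tetrahydronaphthalen-1-ol (racemic mixture of diastereomers) | COc1cccc2c1C(O)(c1ccc3cccc(OC)c3c1OCc1ccccc1)CCC2O[Si](C)(C)C(C)(C)C
F6 | step 5 | 1-[1-(benzyloxy)-8-methoxynaphthalen-2-yl]-8-methoxy-1,2,3,4-tetrahydronaphthalene-1,4-diol (racemic mixture of diastereomers) | COc1cccc2c1C(O)(c1ccc3cccc(OC)c3c1OCc1ccccc1)CCC2O
F7 | step 7 | rac-(1R,4R)-4-[1-(benzyloxy)-8-methoxynaphthalen-2-yl]-5-methoxy-1,2,3,4-tetrahydronaphthalen-1-ol (cis) | COc1cccc2c1[C@@H](c1ccc3cccc(OC)c3c1OCc1ccccc1)CC[C@H]2O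
F8 | step 7 | rac-4-[1-(benzyloxy)-8-methoxynaphthalen-2-yl]-5-methoxy-3,4-dihydronaphthalen-1(2H)-one | COc1cccc2c1C(c1ccc3cccc(OC)c3c1OCc1ccccc1)CCC2=O
F9 | step 7 | (1S,4S)-4-[1-(benzyloxy)-8-methoxynaphthalen-2-yl]-5-methoxy-1,2,3,4-tetrahydronaphthalen-1-ol (cis) | COc1cccc2c1[C@H](c1ccc3cccc(OC)c3c1OCc1ccccc1)CC[C@@H]2O
F10 | step 8 | (1S,4R)-4-[1-(benzyloxy)-8-methoxynaphthalen-2-yl]-5-methoxy-1,2,3,4-tetrahydronaphthalen-1-yl (2S)-methoxy(phenyl)acetate | COc1cccc2c1[C@@H](c1ccc3cccc(OC)c3c1OCc1ccccc1)CC[C@@H]2OC(=O)[C@@H](OC)c1ccccc1
F11 | step 8 | (1R,4S)-4-[1-(benzyloxy)-8-methoxynaphthalen-2-yl]-5-methoxy-1,2,3,4-tetrahydronaphthalen-1-yl (2S)-methoxy(phenyl)acetate | COc1cccc2c1[C@H](c1ccc3cccc(OC)c3c1OCc1ccccc1)CC[C@H]2OC(=O)[C@@H](OC)c1ccccc1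
F12 | step 2 | 1-methoxy-8-(methoxymethoxy)naphthalene | COCOc1cccc2cccc(OC)c12
F13 | step 2 | 2-bromo-8-methoxy-1-(methoxymethoxy)naphthalene | COCOc1c(Br)ccc2cccc(OC)c12
A1 | alternative 1 | ethyl 2-methoxy-6-methylbenzoate | CCOC(=O)c1c(C)cccc1OC
A2 | alternative 1 | tert-butyl({(1S,4S)-5-methoxy-4-[1-(phenylsulfinyl)ethenyl]-1,2,3,4-tetrahydronaphthalen-1-yl}oxy)dimethylsilane (trans; configuration at sulfur not defined) | COc1cccc2c1[C@@H](C(=C)S(=O)c1ccccc1)CC[C@@H]2O[Si](C)(C)C(C)(C)C
A3 | alternative 1 | 2-[(1R,4S)-4-{[tert-butyl(dimethyl)silyl]oxy}-8-methoxy-1,2,3,4-tetrahydronaphthalen-1-yl]-8-methoxynaphthalen-1-ol | COc1cccc2c1[C@@H](c1ccc3cccc(OC)c3c1O)CC[C@@H]2O[Si](C)(C)C(C)(C)C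
A4 | alternative 2 | 2-{[1-(benzyloxy)-8-methoxynaphthalen-2-yl]methyl}-3-methoxybenzaldehyde | COc1cccc(C=O)c1Cc1ccc2cccc(OC)c2c1OCc1ccccc1
A5 | alternative 2 | 3-acryloyl-4-benzyl-1,3-oxazolidin-2-one (one enantiomer; configuration of the auxiliary not encoded in the SMILES of A5 and A6) | C=CC(=O)N1C(=O)OCC1Cc1ccccc1
A6 | alternative 2 | 4-benzyl-3-{[(1R,2R,4R)-4-[1-(benzyloxy)-8-methoxynaphthalen-2-yl]-1-hydroxy-5-methoxy-1,2,3,4-tetrahydronaphthalen-2-yl]carbonyl}-1,3-oxazolidin-2-one (all-cis) | COc1cccc2c1[C@@H](c1ccc3cccc(OC)c3c1OCc1ccccc1)C[C@@H](C(=O)N1C(=O)OCC1Cc1ccccc1)[C@H]2O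
A7 | alternative 3 | 1-(benzyloxy)-2-[(3S,6S)-6-[(tert-butyldimethylsilyl)oxy]-1-[(triisopropylsilyl)oxy]octa-1,7-diyn-3-yl]-8-methoxynaphthalene | C#C[C@@H](O[Si](C)(C)C(C)(C)C)CC[C@@H](C#CO[Si](C(C)C)(C(C)C)C(C)C)c1ccc2cccc(OC)c2c1OCc1ccccc1
A8 | alternative 3 | acetylene (ethyne) | C#C
A9 | alternative 3 | 1-(benzyloxy)-2-[(1R,4S)-4-[(tert-butyldimethylsilyl)oxy]-8-[(triisopropylsilyl)oxy]-1,2,3,4-tetrahydronaphthalen-1-yl]-8-methoxynaphthalene | CC(C)[Si](C(C)C)(C(C)C)Oc1cccc2c1[C@@H](c1ccc3cccc(OC)c3c1OCc1ccccc1)CC[C@@H]2O[Si](C)(C)C(C)(C)C
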